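The numbers in the tables stem from a simulated flask from invented constants; scatter was added.

Suppose a one-step world: starting complex meets incoming ligand, becomes complex with one exchanged and stops there. You then work with s, the fraction of starting complex left, not with the fraction made. These are the flask, the earlier runs and the questions.

| flask | starting complex | incoming ligand | leaving ligand | remark | time |
|---|---|---|---|---|---|
| noon | 0.067 M | 2 equiv | 2 equiv | run made earlier |  |
| winter | 0.15 M | 2 equiv | 2 equiv | run made earlier |  |
| flask | 0.10 M | 2.00 equiv | 2.00 equiv |  | 1.5 h |

- noon (time / min: complex with one exchanged / %, complex with two exchanged / %): 4.00: 4.3, 0.1; 6.00: 7.3, 0; 10.0: 12.6, 1.0; 15.0: 16.4, 0.3; 25.0: 24.7, 2.7; 40.0: 30.9, 6.0; 50.0: 36.1, 8.3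
- winter (time / min: complex with one exchanged / %, complex with two exchanged / %): 4.00: 10.9, 0.4; 6.00: 15.1, 1.4; 10.0: 22.6, 3.3; 15.0: 29.1, 4.3; 25.0: 36.4, 9.6; 40.0: 41.9, 18.7; 50.0: 42.4, 24.0

(readings scatter by 0.5 percentage points)

- the analysis behind the earlier runs scatters by 0.5 percentage points, standard deviation
- a reading or a percentage of complex with two exchanged counts all its forms, free or not

- equivalents of incoming ligand to starting complex, everything else as given, that leave most complex with one exchanged at 1.5 h
- the amount of complex with one exchanged then, in percent of the starting complex charged
- the amount of complex with one exchanged with the amounts as given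

With the ligand held at its charge (pseudo-first-order), ln s falls in step with ligand concentration times time. The winter run read s = 74.1 % at 10.0 min, and the flask gets 6.00 times that winter product by 1.5 h. So its clock, minus ln s, reads 1.80, which leaves s = 0.166 and gives a one-exchanged fraction m of 0.834.

Now let complex with one exchanged take ligand too. Both steps see the same ligand, so on this clock the ligand cancels. The gain in complex with two exchanged, per unit of clock and per unit of m, is the selectivity factor, second step over first. Read between 25.0 min and 50.0 min in both runs together, it is 0.746. Then m = (s^sel − s)/(1 − sel), which tops where s equals sel times m, at s = 0.316 and m = 0.423. With the ligand still held, m falls to 0.377.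

Last, let the ligand run down. I take it to fall to 0.5 of its charge by the end, which shortens the clock to 1.35. My reckoning is then s = 0.260 and m = 0.417. That s is lower than at the top, and scaling the clock with the charge puts the best charge near 1.71 equiv.

The forecast gives 43.3 %, and 43.5 % at 1.9 equiv, calling the flask “slightly past the peak”. Its amount stands above mine, and so does its charge.

The flask gives 43.1 %, and 43.2 % at 1.86 equiv.

    complex with one exchanged + incoming ligand → leaving ligand + complex with two exchanged (k = 0.0724 M⁻¹ min⁻¹)
    starting complex + incoming ligand → leaving ligand + complex with one exchanged (k = 0.102 M⁻¹ min⁻¹)
    crystals ⇌ complex with two exchanged, rate k3*(cs3 - [complex with two exchanged]) while solid is left; crystals form when [complex with two exchanged] > cs3 (solubility = 1.20 mM, k = 0.323 min⁻¹)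

In the flask crystals stand at 26.8 % at the asked time, yet their falling out does not move complex with one exchanged there. In the flask at that time, s over sel times m is 0.867, under one, so with sel as read from the runs it stands past the top. A second flask, the same but charged with 3.40 equiv of incoming ligand, holds s = 10.3 % and m = 33.2 % at 1.50 h, and its ratio is 0.416.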